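**Strategy.** The route rests on disconnecting C14–C1 of the 14-membered carbocycle through the γ,δ-unsaturated ketone formed by the C13 ketone, C14H2, C1 and the isopropenyl alkene. An 18-membered allyl β-keto lactone, in which the C13 acyl chain is esterified with an (S)-configured α-trimethylsilyl allylic alcohol at C16, undergoes a decarboxylative [3,3] shift. This forges C14–C1, contracts the ring to the tetrahydrofuranone-bridged carbocycle and sets C1, leaving an (E)-vinylsilane that acid converts into the isopropenyl group. C8 and C11 are fixed beforehand by reagent control (Sharpless epoxidation, RAMP-hydrazone alkylation); a Still–Gennari olefination and an acylketene macrolactonisation assemble the lactone.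

Key step: step 22

Numbering: carbocycle C1 (isopropenyl CH) to C14 as in the target; C15 is the substituted isopropenyl carbon and C16 its terminal carbon (the silyl carbinol carbon before step 22).

Structure check: the target is (1S,8R,11R,3Z). Lactone 34 carries 8R, 11R, 16S, (3Z) and an (E)-C1=C15 alkene, and this combination leads to (1S) through a suprafacial shift with silicon pseudo-equatorial, so no structure needed correction. The lactone ring has 18 atoms counted through C9–C10 and 17 through the ether oxygen.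

Design remarks: relay from C11 to C8 across the ring oxygen would have to tell CH3 from a CH2 arm, so both centres are set independently by reagent control. The acylketene precursor is carried as a dioxinone, so no late ester cleavage is needed next to the acid-labile α-hydroxy allylsilane. The [3,3] shift is run on the O-silyl derivative of the lactone to lower the temperature.

Assumption: in the Ipc2BCl reduction (step 17) the SiMe3 group behaves as the larger substituent, as with simpler acylsilanes, so that the (+)-reagent gives the (S)-carbinol; this is to be confirmed on 29 by Mosher ester analysis before the material is carried on.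

**Furanone–phosphonate fragment (steps 1–12)**

Step 1
Reactants: 1 2-methylprop-2-en-1-ol
Product: 3 (R)-(2-methyloxiran-2-yl)methyl 4-methylbenzenesulfonate, via (S)-2-methylglycidol 2 (not isolated)
Conditions: Ti(OiPr)4 (5 mol %), L-(+)-DIPT (6 mol %), cumene hydroperoxide, 4 Å MS, CH2Cl2, −20 °C; then TsCl, Et3N, DMAP (cat.), −10 °C
Reagents that add atoms: cumene hydroperoxide CC(C)(OO)c1ccccc1; p-toluenesulfonyl chloride Cc1ccc(cc1)S(Cl)(=O)=O
Why: Sharpless asymmetric epoxidation with in situ sulfonylation; the L-(+)-tartrate catalyst selects the alkene face that gives (S)-2, whose quaternary carbon becomes C8 (the R descriptor of 3 only reflects the changed priorities).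

Step 2
Reactants: 3 (R)-(2-methyloxiran-2-yl)methyl 4-methylbenzenesulfonate
Product: 4 (R)-2-hydroxy-2-methylpent-4-en-1-yl 4-methylbenzenesulfonate
Conditions: CH2=CHMgBr (1.3 equiv), CuI (10 mol %), THF, −40 °C; aq NH4Cl
Reagents that add atoms: vinylmagnesium bromide C=C[Mg]Br
Why: Copper-catalysed Grignard opening of the epoxide at its CH2 terminus (SN2) should outrun displacement of the neopentyl-type tosylate and installs the allyl arm (C7, C6 and one extra carbon) without touching the C8–O bond.

Step 3
Reactants: 4 (R)-2-hydroxy-2-methylpent-4-en-1-yl 4-methylbenzenesulfonate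
Product: 6 (R)-4-methylhept-1-en-6-yn-4-ol, via epoxide 5 (not isolated)
Conditions: LiC≡CH·H2NCH2CH2NH2 (3 equiv), DMSO, rt
Reagents that add atoms: lithium acetylide–ethylenediamine complex [Li]C#C.NCCN
Why: Base-induced closure of the hydroxy tosylate to the epoxide and SN2 alkynylation at its CH2 add the propargyl arm (C9, C10, C11), while C8 is a spectator and keeps its configuration.

Step 4
Reactants: 6 (R)-4-methylhept-1-en-6-yn-4-ol
Product: 7 (5R)-5-methyl-5-(prop-2-en-1-yl)oxolan-3-one
Conditions: Ph3PAuNTf2 (5 mol %), 8-methylquinoline N-oxide (1.5 equiv), MsOH (1.2 equiv), ClCH2CH2Cl, rt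
Reagents that add atoms: 8-methylquinoline N-oxide Cc1cccc2ccc[n+]([O-])c12
Why: Gold-catalysed oxidation of the terminal alkyne to an α-oxo gold carbene and intramolecular O–H insertion by the tertiary homopropargylic alcohol close the tetrahydrofuran-3-one, with C10 as the ketone and C11 as an unsubstituted OCH2.

Step 5
Reactants: 8 2,2,6-trimethyl-4H-1,3-dioxin-4-one
Product: 9 6-(bromomethyl)-2,2-dimethyl-4H-1,3-dioxin-4-one
Conditions: LDA, THF, −78 °C; BrCCl2CCl2Br, −78 °C
Reagents that add atoms: 1,2-dibromo-1,1,2,2-tetrachloroethane BrC(Cl)(Cl)C(Cl)(Cl)Br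
Why: γ-Halogenation of the lithium dienolate of the dioxinone with a positive-halogen donor, the bromo counterpart of the established hexachloroethane chlorination.

Step 6
Reactants: 7 (5R)-5-methyl-5-(prop-2-en-1-yl)oxolan-3-one; 10 RAMP, (R)-1-amino-2-(methoxymethyl)pyrrolidine
Product: 11 RAMP hydrazone of 7
Conditions: cyclohexane, reflux, Dean–Stark
Reagents that add atoms: none
Why: Hydrazone formation places the Enders auxiliary on C10.

Step 7
Reactants: 11 RAMP hydrazone of 7; 9 6-(bromomethyl)-2,2-dimethyl-4H-1,3-dioxin-4-one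
Product: 12 C11-alkylated hydrazone (11R)
Conditions: LDA (1.1 equiv), THF, 0 °C; then 9, −100 → −78 °C
Reagents that add atoms: none
Why: Enders RAMP-hydrazone alkylation: the azaenolate should form at the unhindered OCH2 (C11) and not at the neopentyl C9, and the chelated auxiliary directs the activated bromide to the face that gives (11R), which makes C11–C12 and brings C12, C13, C14 and the future lactone carbon as a masked acylketene.

Step 8
Reactants: 12 C11-alkylated hydrazone
Product: 13 6-{[(2R,5R)-5-methyl-3-oxo-5-(prop-2-en-1-yl)oxolan-2-yl]methyl}-2,2-dimethyl-4H-1,3-dioxin-4-one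
Conditions: sat. aq oxalic acid, Et2O, rt
Reagents that add atoms: water O
Why: Mild acidic hydrazone hydrolysis frees the C10 ketone without epimerising the adjacent C11 centre and returns the auxiliary.

Step 9
Reactants: 13 allyl furanone dioxinone
Product: 15 C6 aldehyde, via diol 14 (not isolated)
Conditions: OsO4 (2 mol %), NaIO4 (4 equiv), 2,6-lutidine, dioxane–H2O (3:1), rt
Reagents that add atoms: sodium periodate [Na+].[O-]I(=O)(=O)=O; water O
Why: Lemieux–Johnson cleavage of the electron-rich terminal alkene (the electron-poor dioxinone C=C should be left) reveals C6 as the aldehyde.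

Step 10
Reactants: 15 C6 aldehyde
Product: 16 C6 carboxylic acid
Conditions: NaClO2, NaH2PO4, 2-methylbut-2-ene, t-BuOH–H2O, 0 °C → rt
Reagents that add atoms: sodium chlorite [Na+].[O-]Cl=O
Why: Pinnick oxidation under buffered conditions that should not epimerise C11 or open the β-alkoxy acid.

Step 11
Reactants: 16 C6 carboxylic acid
Product: 19 bromomethyl ketone, via acid chloride 17 (not isolated), via diazoketone 18 (not isolated)
Conditions: (COCl)2, DMF (cat.), CH2Cl2, 0 °C; evaporate; Me3SiCHN2, THF–MeCN, 0 °C; then 48% aq HBr, 0 °C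
Reagents that add atoms: (trimethylsilyl)diazomethane C[Si](C)(C)C=[N+]=[N-]; hydrogen bromide Br
Why: Acylation of the diazoalkane (first stage of the Arndt–Eistert sequence) and hydrobromination of the diazoketone add C5 as a bromomethyl ketone without enolate chemistry at C7, C9 or C11.

Step 12
Reactants: 19 bromomethyl ketone; 20 methyl bis(2,2,2-trifluoroethyl)phosphonoacetate
Product: 21 α-(2-oxoalkyl) Still–Gennari phosphonate (C4 epimers)
Conditions: 20 (2 equiv), NaH (1.9 equiv), THF, 0 °C; then 19, 0 °C → rt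
Reagents that add atoms: none
Why: SN2 alkylation of the stabilised phosphonoacetate anion by the α-bromo ketone forms C4–C5; the excess anion limits dialkylation and both C4 epimers converge in the olefination.

**Silyl carbinol fragment (steps 13–19)**

Step 13
Reactants: 22 3-[(tert-butyldimethylsilyl)oxy]propanal; 23 2-(triphenylphosphoranylidene)propanal
Product: 24 (2E)-5-[(tert-butyldimethylsilyl)oxy]-2-methylpent-2-enal
Conditions: toluene, 80 °C
Reagents that add atoms: none
Why: Wittig olefination with a stabilised formyl ylide should give the (E)-trisubstituted enal, which fixes the C1=C15 geometry.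

Step 14
Reactants: 24 (2E)-enal
Product: 25 (2E)-5-[(tert-butyldimethylsilyl)oxy]-2-methylpent-2-en-1-ol
Conditions: NaBH4, CeCl3·7H2O, MeOH, 0 °C
Reagents that add atoms: none
Why: Luche 1,2-reduction gives the allylic alcohol and leaves the alkene geometry alone.

Step 15
Reactants: 25 (2E)-allylic alcohol
Product: 27 rac-(2E)-5-[(tert-butyldimethylsilyl)oxy]-2-methyl-1-(trimethylsilyl)pent-2-en-1-ol, via trimethylsilyl ether 26 (not isolated)
Conditions: n-BuLi (1.05 equiv), THF, −78 °C; Me3SiCl, −78 → 0 °C; then t-BuLi (1.3 equiv), −78 → −35 °C; AcOH, −78 °C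
Reagents that add atoms: chlorotrimethylsilane C[Si](C)(C)Cl
Why: O-silylation, lithiation at the allylic α-oxy carbon and retro-[1,2]-Brook migration of silicon from O to C16 give the racemic α-silyl allylic alcohol.

Step 16
Reactants: 27 racemic α-silyl allylic alcohol
Product: 28 (2E)-5-[(tert-butyldimethylsilyl)oxy]-2-methyl-1-(trimethylsilyl)pent-2-en-1-one
Conditions: (COCl)2, DMSO, CH2Cl2, −78 °C; Et3N
Reagents that add atoms: none
Why: Swern oxidation of an α-silyl carbinol to the α,β-unsaturated acylsilane under conditions that avoid alkoxide-triggered Brook rearrangement.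

Step 17
Reactants: 28 acylsilane
Product: 29 (1S,2E)-5-[(tert-butyldimethylsilyl)oxy]-2-methyl-1-(trimethylsilyl)pent-2-en-1-ol
Conditions: (+)-Ipc2BCl (from (−)-α-pinene, 1.5 equiv), THF, −25 °C → rt; then HN(CH2CH2OH)2, Et2O
Reagents that add atoms: none
Why: Asymmetric 1,2-reduction of the acylsilane with B-chlorodiisopinocampheylborane through the usual boat transition state, with SiMe3 in the place of the large group, should deliver hydride to the face that gives the (S)-carbinol at C16.

Step 18
Reactants: 29 (S)-silyl carbinol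
Product: 30 (1S,2E)-2-methyl-1-(trimethylsilyl)pent-2-ene-1,5-diol
Conditions: HF·pyridine, pyridine, THF, 0 °C → rt
Reagents that add atoms: none
Why: Buffered fluoride desilylation removes the primary TBS ether and should leave the C–Si bond of the acid-sensitive α-hydroxy allylsilane intact.

Step 19
Reactants: 30 diol
Product: 31 (3E,5S)-5-hydroxy-4-methyl-5-(trimethylsilyl)pent-3-enal
Conditions: TEMPO (10 mol %), PhI(OAc)2 (1.1 equiv), CH2Cl2, rt; used at once
Reagents that add atoms: none
Why: Oxoammonium (TEMPO) oxidation is selective for the primary alcohol over the hindered secondary silyl carbinol, and the (E)-alkene prevents lactol formation.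

**Union, macrolactone, ring contraction (steps 20–23)**

Step 20
Reactants: 21 phosphonate; 31 hydroxy aldehyde
Product: 32 methyl (2Z,5E,7S)-2-(3-{(2R,5R)-5-[(2,2-dimethyl-4-oxo-4H-1,3-dioxin-6-yl)methyl]-2-methyl-4-oxooxolan-2-yl}-2-oxopropyl)-7-hydroxy-6-methyl-7-(trimethylsilyl)hepta-2,5-dienoate
Conditions: 21, KHMDS (0.98 equiv), 18-crown-6 (4 equiv), THF, −78 °C; then 31, −78 °C
Reagents that add atoms: none
Why: Still–Gennari olefination of the α-substituted bis(trifluoroethyl) phosphonate forms C3=C4 with the ester cis to C2 (Z) under kinetic control; a slight deficit of base at −78 °C should spare the β,γ-unsaturated aldehyde, the free carbinol and the β-alkoxy ketones.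

Step 21
Reactants: 32 seco hydroxy dioxinone
Product: 34 18-membered β-keto macrolactone (8R,11R,16S,3Z,1(15)E), via acylketene 33 (not isolated)
Conditions: toluene, 110 °C, syringe-pump addition (final 0.5 mM)
Reagents that add atoms: none
Why: Thermal retro-[4+2] of the dioxinone releases acetone and the C13 acylketene, which the C16 hydroxyl captures intramolecularly (acylketene macrolactonisation) to give the allyl β-keto lactone.

Step 22
Reactants: 34 18-membered β-keto macrolactone
Product: 38 (E)-vinylsilane analogue of the target, via silyl ketene acetal 35 (not isolated), via silyl ester 36 (not isolated), via β-keto acid 37 (not isolated)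
Conditions: BSA (1.5 equiv), toluene (1 mM), rt then 95–110 °C; then THF–H2O–AcOH (4:1:1), 45 °C
Reagents that add atoms: none
Why: Proposed new method: BSA should silylate only the strongly enolised β-keto lactone, and 1,5-O,O-silyl migration gives the silyl ketene acetal 35, whose six-atom array C14=C(OSi)–O–C16–C15=C1 undergoes a suprafacial [3,3] shift that forms C14–C1 as C16–O breaks; hydrolysis of silyl ester 36 and loss of CO2 from β-keto acid 37 give 38. The closest known reactions are the thermal and silyl-enol-mediated Carroll rearrangements, the Ireland–Claisen ring contraction of macrolactones and the 1,3-chirality transfer from α-silyl allylic esters to (E)-vinylsilanes. The 14-membered carbocycle closes by sigmatropic ring contraction of the 18-membered lactone, so the C–C ring bond is made inside a six-membered transition state and not by end-to-end cyclisation. C1 is controlled by the (S)-C16 carbinol: bond making and bond breaking occur on the same face of the allyl unit, and with SiMe3 pseudo-equatorial (the path to the (E)-vinylsilane, favoured because an axial silyl group would clash with the OSiMe3 group on the ketene acetal carbon) this face gives (1S). The step needs π-face selectivity at the (E)-C1=C15 alkene and chemoselective enolisation; the first rests on the carbinol centre and the size of silicon, the second on the acidity of the β-keto lactone, and chair or boat geometry is irrelevant because C14 ends as CH2.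

Step 23
Reactants: 38 (E)-vinylsilane
Product: 39 target, CNP0163183.3
Conditions: CF3CO2H (10 equiv), CH2Cl2, 0 °C, short contact; aq NaHCO3
Reagents that add atoms: none
Why: Ipso-protonation of the vinylsilane gives a tertiary β-silyl cation at C15 that loses silicon (protodesilylation), which should unveil the isopropenyl group faster than the product alkene or the C11 centre can react at 0 °C.

**Compound list**

1 | 2-methylprop-2-en-1-ol | C=C(C)CO | starting material
2 | (S)-2-methylglycidol, (2S)-(2-methyloxiran-2-yl)methanol | C[C@]1(CO)CO1 | intermediate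
3 | (R)-(2-methyloxiran-2-yl)methyl 4-methylbenzenesulfonate | C[C@]1(COS(=O)(=O)c2ccc(C)cc2)CO1 | intermediate
4 | (R)-2-hydroxy-2-methylpent-4-en-1-yl 4-methylbenzenesulfonate | C=CC[C@@](C)(O)COS(=O)(=O)c1ccc(C)cc1 | intermediate
5 | (R)-2-methyl-2-(prop-2-en-1-yl)oxirane | C=CC[C@]1(C)CO1 | intermediate
6 | (R)-4-methylhept-1-en-6-yn-4-ol | C=CC[C@@](C)(O)CC#C | intermediate
7 | (5R)-5-methyl-5-(prop-2-en-1-yl)oxolan-3-one | C=CC[C@]1(C)CC(=O)CO1 | intermediate
8 | 2,2,6-trimethyl-4H-1,3-dioxin-4-one | CC1=CC(=O)OC(C)(C)O1 | starting material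
9 | 6-(bromomethyl)-2,2-dimethyl-4H-1,3-dioxin-4-one | BrCC1=CC(=O)OC(C)(C)O1 | intermediate
10 | RAMP, (R)-1-amino-2-(methoxymethyl)pyrrolidine | COC[C@H]1CCCN1N | starting material
11 | (5R)-N-[(2R)-2-(methoxymethyl)pyrrolidin-1-yl]-5-methyl-5-(prop-2-en-1-yl)oxolan-3-imine | C=CC[C@]1(C)CC(=NN2CCC[C@@H]2COC)CO1 | intermediate
12 | 6-{[(2R,5R)-3-{[(2R)-2-(methoxymethyl)pyrrolidin-1-yl]imino}-5-methyl-5-(prop-2-en-1-yl)oxolan-2-yl]methyl}-2,2-dimethyl-4H-1,3-dioxin-4-one | C=CC[C@]1(C)CC(=NN2CCC[C@@H]2COC)[C@@H](CC2=CC(=O)OC(C)(C)O2)O1 | intermediate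
13 | 6-{[(2R,5R)-5-methyl-3-oxo-5-(prop-2-en-1-yl)oxolan-2-yl]methyl}-2,2-dimethyl-4H-1,3-dioxin-4-one | C=CC[C@]1(C)CC(=O)[C@@H](CC2=CC(=O)OC(C)(C)O2)O1 | intermediate
14 | 6-{[(2R,5R)-5-(2,3-dihydroxypropyl)-5-methyl-3-oxooxolan-2-yl]methyl}-2,2-dimethyl-4H-1,3-dioxin-4-one (carbinol epimers) | OCC(O)C[C@]1(C)CC(=O)[C@@H](CC2=CC(=O)OC(C)(C)O2)O1 | intermediate
15 | 2-[(2R,5R)-5-[(2,2-dimethyl-4-oxo-4H-1,3-dioxin-6-yl)methyl]-2-methyl-4-oxooxolan-2-yl]acetaldehyde | O=CC[C@]1(C)CC(=O)[C@@H](CC2=CC(=O)OC(C)(C)O2)O1 | intermediate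
16 | 2-[(2S,5R)-5-[(2,2-dimethyl-4-oxo-4H-1,3-dioxin-6-yl)methyl]-2-methyl-4-oxooxolan-2-yl]acetic acid (same geometry as 15; descriptor changes with priorities) | OC(=O)C[C@]1(C)CC(=O)[C@@H](CC2=CC(=O)OC(C)(C)O2)O1 | intermediate
17 | 2-[(2S,5R)-5-[(2,2-dimethyl-4-oxo-4H-1,3-dioxin-6-yl)methyl]-2-methyl-4-oxooxolan-2-yl]acetyl chloride | ClC(=O)C[C@]1(C)CC(=O)[C@@H](CC2=CC(=O)OC(C)(C)O2)O1 | intermediate
18 | 6-{[(2R,5R)-5-(3-diazo-2-oxopropyl)-5-methyl-3-oxooxolan-2-yl]methyl}-2,2-dimethyl-4H-1,3-dioxin-4-one | [N-]=[N+]=CC(=O)C[C@]1(C)CC(=O)[C@@H](CC2=CC(=O)OC(C)(C)O2)O1 | intermediate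
19 | 6-{[(2R,5S)-5-(3-bromo-2-oxopropyl)-5-methyl-3-oxooxolan-2-yl]methyl}-2,2-dimethyl-4H-1,3-dioxin-4-one | BrCC(=O)C[C@]1(C)CC(=O)[C@@H](CC2=CC(=O)OC(C)(C)O2)O1 | intermediate
20 | methyl bis(2,2,2-trifluoroethyl)phosphonoacetate | COC(=O)CP(=O)(OCC(F)(F)F)OCC(F)(F)F | starting material
21 | methyl 2-[bis(2,2,2-trifluoroethoxy)phosphoryl]-5-[(2R,5R)-5-[(2,2-dimethyl-4-oxo-4H-1,3-dioxin-6-yl)methyl]-2-methyl-4-oxooxolan-2-yl]-4-oxopentanoate (both C2 epimers) | COC(=O)C(CC(=O)C[C@]1(C)CC(=O)[C@@H](CC2=CC(=O)OC(C)(C)O2)O1)P(=O)(OCC(F)(F)F)OCC(F)(F)F | intermediate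
22 | 3-[(tert-butyldimethylsilyl)oxy]propanal | O=CCCO[Si](C)(C)C(C)(C)C | starting material
23 | 2-(triphenylphosphoranylidene)propanal | CC(C=O)=P(c1ccccc1)(c1ccccc1)c1ccccc1 | starting material
24 | (2E)-5-[(tert-butyldimethylsilyl)oxy]-2-methylpent-2-enal | O=C/C(C)=C/CCO[Si](C)(C)C(C)(C)C | intermediate
25 | (2E)-5-[(tert-butyldimethylsilyl)oxy]-2-methylpent-2-en-1-ol | OC/C(C)=C/CCO[Si](C)(C)C(C)(C)C | intermediate
26 | tert-butyldimethyl{[(3E)-4-methyl-5-[(trimethylsilyl)oxy]pent-3-en-1-yl]oxy}silane | C[Si](C)(C)OC/C(C)=C/CCO[Si](C)(C)C(C)(C)C | intermediate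
27 | rac-(2E)-5-[(tert-butyldimethylsilyl)oxy]-2-methyl-1-(trimethylsilyl)pent-2-en-1-ol | C[Si](C)(C)C(O)/C(C)=C/CCO[Si](C)(C)C(C)(C)C | intermediate
28 | (2E)-5-[(tert-butyldimethylsilyl)oxy]-2-methyl-1-(trimethylsilyl)pent-2-en-1-one | C[Si](C)(C)C(=O)/C(C)=C/CCO[Si](C)(C)C(C)(C)C | intermediate
29 | (1S,2E)-5-[(tert-butyldimethylsilyl)oxy]-2-methyl-1-(trimethylsilyl)pent-2-en-1-ol | C[Si](C)(C)[C@H](O)/C(C)=C/CCO[Si](C)(C)C(C)(C)C | intermediate
30 | (1S,2E)-2-methyl-1-(trimethylsilyl)pent-2-ene-1,5-diol | C[Si](C)(C)[C@H](O)/C(C)=C/CCO | intermediate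
31 | (3E,5S)-5-hydroxy-4-methyl-5-(trimethylsilyl)pent-3-enal | C[Si](C)(C)[C@H](O)/C(C)=C/CC=O | intermediate
32 | methyl (2Z,5E,7S)-2-(3-{(2R,5R)-5-[(2,2-dimethyl-4-oxo-4H-1,3-dioxin-6-yl)methyl]-2-methyl-4-oxooxolan-2-yl}-2-oxopropyl)-7-hydroxy-6-methyl-7-(trimethylsilyl)hepta-2,5-dienoate | C[Si](C)(C)[C@H](O)/C(C)=C/C/C=C(\C(=O)OC)CC(=O)C[C@]1(C)CC(=O)[C@@H](CC2=CC(=O)OC(C)(C)O2)O1 | intermediate
33 | acylketene from 32 (C13 acyl ketene, C14=C=O) | C[Si](C)(C)[C@H](O)/C(C)=C/C/C=C(\C(=O)OC)CC(=O)C[C@]1(C)CC(=O)[C@@H](CC(=O)C=C=O)O1 | intermediate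
34 | 18-membered β-keto macrolactone of the (16S)-silyl carbinol (8R,11R,3Z,1(15)E) | O=C1CC(=O)C[C@H]2O[C@@](C)(CC2=O)CC(=O)C/C(C(=O)OC)=C/C/C=C(C)/[C@H]([Si](C)(C)C)O1 | intermediate
35 | O-trimethylsilyl ketene acetal of 34 (in equilibrium with the 13-O-silyl enol ether) | C[Si](C)(C)O/C1=C\C(=O)C[C@H]2O[C@@](C)(CC2=O)CC(=O)C/C(C(=O)OC)=C/C/C=C(C)/[C@H]([Si](C)(C)C)O1 | intermediate
36 | trimethylsilyl ester of the ring-contracted C14 carboxylic acid (C14 epimers) | C[Si](C)(C)/C=C(\C)[C@H]1C/C=C(\C(=O)OC)CC(=O)C[C@]2(C)CC(=O)[C@@H](CC(=O)C1C(=O)O[Si](C)(C)C)O2 | intermediate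
37 | 14-membered β-keto acid, CO2H on C14 (C14 epimers) | C[Si](C)(C)/C=C(\C)[C@H]1C/C=C(\C(=O)OC)CC(=O)C[C@]2(C)CC(=O)[C@@H](CC(=O)C1C(=O)O)O2 | intermediate
38 | (E)-vinylsilane analogue of the target, C1 bears (E)-C(CH3)=CH–SiMe3 (1S,8R,11R,3Z) | C[Si](C)(C)/C=C(\C)[C@H]1C/C=C(\C(=O)OC)CC(=O)C[C@]2(C)CC(=O)[C@@H](CC(=O)C1)O2 | intermediate
39 | CNP0163183.3 (1S,8R,11R,3Z) | C=C(C)[C@H]1C/C=C(\C(=O)OC)CC(=O)C[C@]2(C)CC(=O)[C@@H](CC(=O)C1)O2 | target

**Step count and risk**

Total: 23 steps. Longest linear sequence: 15 steps (1–4, 6–12, 20–23). Side branches: step 5 (one step) and steps 13–19 (seven steps).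

Steps most likely to fail:

1. Step 22 (Proposed new method). The [3,3] shift may be outrun by thermal decay of the lactone: retro-oxa-Michael opening of the furanone, reversion of the β-keto lactone to the acylketene, or hydrogen shifts in the skipped diene. It may also leak through the axial-silyl pathway and lose face selectivity at C1. Fallback: a palladium-catalysed decarboxylative allylic alkylation of the same lactone (Pd2(dba)3, PPh3 or dppe, THF, 25–40 °C). Ionisation of the allylic ester, loss of CO2 and recombination of the C14 enolate at the allyl terminus remote from silicon proceed with overall retention, hence with the same sense at C1, at or near room temperature. The fallback sets out from 34 and returns directly at 38; it makes no compound outside the list (F0).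

2. Step 7. The azaenolate may be quenched by proton transfer from the acidic bromide 9, or may add to its carbonyl group instead of displacing bromide. Fallback: build the masked acylketene stepwise. Setting out from 11, alkylation under the same conditions with tert-butyl bromoacetate gives tert-butyl 2-[(2R,5R)-3-{[(2R)-2-(methoxymethyl)pyrrolidin-1-yl]imino}-5-methyl-5-(prop-2-en-1-yl)oxolan-2-yl]acetate F1. Oxalic acid hydrolysis gives the keto ester F2, and CF3CO2H in CH2Cl2 frees the acid F3. Coupling with Meldrum's acid (EDC, DMAP) gives the acyl Meldrum's acid F4. Heating F4 in toluene–acetone converts it through the acylketene into the dioxinone, and the route is rejoined at 13.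

3. Step 21. Intermolecular capture of the acylketene (oligomers) or its reversible capture by the C10 or C6 carbonyl groups may outpace closure onto the hindered C16 hydroxyl. Fallback: separate acylketene generation from ring closure. Setting out from 32, thermolysis in toluene at 100 °C with excess 2-methylpropane-2-thiol gives the S-tert-butyl β-keto thioester F5. Thiophilic activation with silver trifluoroacetate and Na2HPO4 in THF at room temperature under high dilution closes the lactone, and the route is rejoined at 34.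

**Further compounds**

F0 | step 22 | none | none
F1 | step 7 | tert-butyl 2-[(2R,5R)-3-{[(2R)-2-(methoxymethyl)pyrrolidin-1-yl]imino}-5-methyl-5-(prop-2-en-1-yl)oxolan-2-yl]acetate | C=CC[C@]1(C)CC(=NN2CCC[C@@H]2COC)[C@@H](CC(=O)OC(C)(C)C)O1
F2 | step 7 | tert-butyl 2-[(2R,5R)-5-methyl-3-oxo-5-(prop-2-en-1-yl)oxolan-2-yl]acetate | C=CC[C@]1(C)CC(=O)[C@@H](CC(=O)OC(C)(C)C)O1
F3 | step 7 | 2-[(2R,5R)-5-methyl-3-oxo-5-(prop-2-en-1-yl)oxolan-2-yl]acetic acid | C=CC[C@]1(C)CC(=O)[C@@H](CC(=O)O)O1
F4 | step 7 | 5-{1-hydroxy-2-[(2R,5R)-5-methyl-3-oxo-5-(prop-2-en-1-yl)oxolan-2-yl]ethylidene}-2,2-dimethyl-1,3-dioxane-4,6-dione | C=CC[C@]1(C)CC(=O)[C@@H](CC(O)=C2C(=O)OC(C)(C)OC2=O)O1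
F5 | step 21 | methyl (2Z,5E,7S)-2-(3-{(2R,5R)-5-[4-(tert-butylsulfanyl)-2,4-dioxobutyl]-2-methyl-4-oxooxolan-2-yl}-2-oxopropyl)-7-hydroxy-6-methyl-7-(trimethylsilyl)hepta-2,5-dienoate | C[Si](C)(C)[C@H](O)/C(C)=C/C/C=C(\C(=O)OC)CC(=O)C[C@]1(C)CC(=O)[C@@H](CC(=O)CC(=O)SC(C)(C)C)O1
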